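The eleven-membered ring (C1 quaternary, C2=C3, C4 carbinol, C5–C6 oxirane, C7, C8, C9=C10, C11) is closed between the oxirane methine C6 and its CH2 neighbour C7. The cis-fused C5–C6 oxirane is read as a latent (Z)-trisubstituted olefin, and the C7–C8 bridge beside C9=C10 as the former vinyl arm of a 2-substituted 1,3-diene. In one operation, 9-BBN hydroborates that vinyl arm and an intramolecular B-alkyl Suzuki–Miyaura coupling with a (Z)-vinyl iodide forges the C(sp2)–C(sp3) bond and the macrocycle with retention of geometry. The precursor is an acyclic iodo-pentaene bearing the quaternary centre and the (S)-carbinol, whose hydroxyl then directs the epoxidation.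

Key step: step 13

Remarks:
- Locants C1–C11 are the ring atoms as defined above; C20 is the hydroxymethyl carbon on C9; "homoprenyl" is 4-methylpent-3-en-1-yl.
- Assumption: the chiral sulfonate-bearing NHC ligand of step 2 is used in the antipode that delivers the (S)-quaternary centre.
- Assumption: (−)-MIB in step 12 transfers the alkenyl group to the Si face of the aldehyde (the usual sense for this ligand class), which corresponds to 4S here; both ligands are available in either antipode should the sense be opposite.

Step 1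
Reactants: 1 geraniol
Product: 2 geranyl diethyl phosphate
Conditions: ClP(O)(OEt)2, pyridine, DMAP (cat.), CH2Cl2, 0 °C → rt
Reagents that add atoms: diethyl chlorophosphate, CCOP(=O)(Cl)OCC
Why: O-phosphorylation of a primary allylic alcohol under basic conditions should proceed without allylic transposition and installs the leaving group for the SN2′ step.

Step 2
Reactants: 2 geranyl diethyl phosphate
Product: 3 (S)-[3-ethenyl-3,7-dimethyloct-6-en-1-yn-1-yl]trimethylsilane
Conditions: (i-Bu)2Al–C≡C–SiMe3 (from HC≡CSiMe3, DIBAL-H, Et3N 5 mol%, hexanes, 0 → 22 °C), CuCl2·2H2O (2.5 mol%), chiral sulfonate-bearing NHC–Ag complex (1.25 mol%), THF, −30 °C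
Reagents that add atoms: ethynyltrimethylsilane, C#C[Si](C)(C)C
Why: Cu–NHC-catalysed enantioselective allylic substitution should deliver the alkynyl group SN2′ to the γ,γ-disubstituted terminus of the geranyl phosphate, so the all-carbon quaternary centre C1 is set (S) by the chiral ligand, a reaction class documented for geranyl-type phosphates with alkynylaluminium reagents.

Step 3
Reactants: 3 (S)-[3-ethenyl-3,7-dimethyloct-6-en-1-yn-1-yl]trimethylsilane
Product: 5 (S)-3,7-dimethyl-3-[(trimethylsilyl)ethynyl]oct-6-en-1-ol, via B-alkyl-9-BBN adduct 4 (not isolated)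
Conditions: 9-BBN (1.1 equiv), THF, 0 °C → rt; then aq NaOH, 30% H2O2, 0 °C
Reagents that add atoms: hydrogen peroxide, OO
Why: Hydroboration–oxidation; 9-BBN should add anti-Markovnikov to the monosubstituted vinyl group in preference to the trisubstituted olefin and the silylalkyne, and the cold methanol-free oxidative work-up should leave the C(sp)–Si bond intact.

Step 4
Reactants: 5 (S)-3,7-dimethyl-3-[(trimethylsilyl)ethynyl]oct-6-en-1-ol
Product: 6 (S)-3,7-dimethyl-3-[(trimethylsilyl)ethynyl]oct-6-enal
Conditions: Dess–Martin periodinane, NaHCO3, CH2Cl2, 0 °C → rt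
Reagents that add atoms: none
Why: Dess–Martin oxidation of a primary alcohol should stop at the aldehyde, which has no epimerisable centre (the β-carbon is quaternary).

Step 5
Reactants: 6 (S)-3,7-dimethyl-3-[(trimethylsilyl)ethynyl]oct-6-enal
Product: 7 (S)-1,1-dibromo-4,8-dimethyl-4-[(trimethylsilyl)ethynyl]nona-1,7-diene
Conditions: CBr4, PPh3, Zn, CH2Cl2, rt
Reagents that add atoms: carbon tetrabromide, BrC(Br)(Br)Br
Why: Corey–Fuchs dibromo-olefination (Wittig reaction of Ph3P=CBr2) adds the carbon that becomes C9 under neutral conditions tolerated by the silylalkyne and the trisubstituted olefin.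

Step 6
Reactants: 7 (S)-1,1-dibromo-4,8-dimethyl-4-[(trimethylsilyl)ethynyl]nona-1,7-diene
Product: 9 (S)-5,9-dimethyl-5-[(trimethylsilyl)ethynyl]dec-8-en-2-yn-1-ol, via lithium acetylide 8 (not isolated)
Conditions: n-BuLi (2.2 equiv), THF, −78 → 0 °C; (CH2O)n, 0 °C → rt; aq NH4Cl
Reagents that add atoms: formaldehyde (as paraformaldehyde), C=O
Why: Second stage of the Corey–Fuchs sequence: Br/Li exchange and Fritsch–Buttenberg–Wiechell 1,2-shift should give the lithium acetylide, which is hydroxymethylated in the same flask to install C20, while the silyl cap keeps the other alkyne inert.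

Step 7
Reactants: 9 (S)-5,9-dimethyl-5-[(trimethylsilyl)ethynyl]dec-8-en-2-yn-1-ol
Product: 11 (2E,5S)-2-ethenyl-5,9-dimethyl-5-[(trimethylsilyl)ethynyl]deca-2,8-dien-1-ol, via alkenylmagnesium chelate 10 (not isolated)
Conditions: CH2=CHMgCl (5 equiv), cyclohexane/THF, reflux; aq NH4Cl, 0 °C
Reagents that add atoms: vinylmagnesium chloride, C=C[Mg]Cl
Why: Chelation-controlled anti-carbomagnesiation of a propargylic alcohol: the magnesium alkoxide should direct the vinyl group to the proximal alkyne carbon (C9) and magnesium to C10 on the opposite side, so protonolysis leaves the vinyl arm cis to C11 and fixes the C9=C10 geometry.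

Step 8
Reactants: 11 (2E,5S)-2-ethenyl-5,9-dimethyl-5-[(trimethylsilyl)ethynyl]deca-2,8-dien-1-ol
Product: 12 tert-butyldimethylsilyl ether of 11
Conditions: TBSCl, imidazole, DMF, rt
Reagents that add atoms: tert-butyldimethylsilyl chloride, CC(C)(C)[Si](C)(C)Cl
Why: Standard silylation of the primary allylic alcohol masks the C20 hydroxyl so that it cannot later direct epoxidation of C9=C10.

Step 9
Reactants: 12 tert-butyldimethylsilyl ether of 11
Product: 13 tert-butyl{[(2E,5S)-2-ethenyl-5-ethynyl-5,9-dimethyldeca-2,8-dien-1-yl]oxy}dimethylsilane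
Conditions: K2CO3, MeOH, rt
Reagents that add atoms: none
Why: Methanolysis should cleave only the C(sp)–Si bond (protodesilylation of an alkynylsilane), the TBS ether being stable to carbonate in methanol.

Step 10
Reactants: 14 prop-2-yn-1-ol
Product: 16 (Z)-3-iodo-2-methylprop-2-en-1-ol, via alkenylmagnesium alkoxide 15 (not isolated)
Conditions: MeMgBr (2.5 equiv), CuI (10 mol%), THF, −10 °C → rt; then I2, −10 °C
Reagents that add atoms: methylmagnesium bromide, C[Mg]Br; iodine, II
Why: Copper-catalysed anti-carbomagnesiation of propargyl alcohol should place methyl on the internal carbon and magnesium on the terminus within a five-membered alkoxide chelate, so iodinolysis with retention gives the Z-iodoalkene.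

Step 11
Reactants: 16 (Z)-3-iodo-2-methylprop-2-en-1-ol
Product: 17 (Z)-3-iodo-2-methylprop-2-enal
Conditions: MnO2, CH2Cl2, rt, dark; used at once
Reagents that add atoms: none
Why: Neutral heterogeneous allylic oxidation with MnO2 should give the enal without acid or base that would promote Z → E isomerisation.

Step 12
Reactants: 13 tert-butyl{[(2E,5S)-2-ethenyl-5-ethynyl-5,9-dimethyldeca-2,8-dien-1-yl]oxy}dimethylsilane; 17 (Z)-3-iodo-2-methylprop-2-enal
Product: 20 acyclic (1S,4S)-iodo-pentaenol, via alkenylborane 18 (not isolated), via alkenylzinc 19 (not isolated)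
Conditions: Cy2BH (from BH3·SMe2, cyclohexene), toluene, 0 °C → rt; Me2Zn, −78 °C; (−)-MIB (5 mol%), then 17, −20 → 0 °C; aq NH4Cl
Reagents that add atoms: none
Why: Syn-hydroboration of the terminal alkyne (faster than that of the conjugated diene terminus) should give the (E)-alkenylborane, boron-to-zinc transmetalation the alkenylzinc, and amino-alcohol-catalysed 1,2-addition to the enal should set C4 as S by ligand-controlled Si-face attack (catalytic asymmetric alkenylzinc addition).

Step 13
Reactants: 20 acyclic (1S,4S)-iodo-pentaenol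
Product: 22 (1S,4S)-macrocyclic allylic alcohol, via bis-borylated intermediate 21 (not isolated)
Conditions: 9-BBN (2.2 equiv), THF, 0 °C → rt; then slow addition to PdCl2(dppf) (15 mol%), AsPh3 (30 mol%), Cs2CO3, degassed THF/DMF/H2O, 50 °C, final concentration about 1 mM
Reagents that add atoms: none
Why: 9-BBN should first cap the C4 hydroxyl as a borinate and then add anti-Markovnikov to the CH=CH2 terminus of the 2-substituted 1,3-diene, placing boron on C7; under Pd(0) and aqueous carbonate the vinyl iodide undergoes oxidative addition, the hydroxide-activated B-alkyl group transmetalates and reductive elimination forms the C6–C7 bond (intramolecular B-alkyl Suzuki–Miyaura coupling, a reaction type with precedent in macrocyclisation). The eleven-membered ring is closed by reductive elimination from a twelve-membered alkyl(alkenyl)palladacycle, a C(sp3)–C(sp2) closure that places the iodoalkene carbons in the ring with retention of geometry. No stereocentre is created: C1 and C4 are carried through, and the cis C5=C6 geometry required for the cis-oxirane comes from the vinyl iodide. The step needs hydroboration of one olefin out of five, which the steric bias of 9-BBN for the only monosubstituted terminus and the stoichiometry should secure. It also needs cyclisation over oligomerisation, secured by slow addition at high dilution and helped by the Z-iodoalkene, the ring-cis C9=C10 olefin and the quaternary C1, which turn the chain ends towards each other. β-Hydride elimination from the homoallylic alkylpalladium should be held back by the wide-bite-angle dppf ligand.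

Step 14
Reactants: 22 (1S,4S)-macrocyclic allylic alcohol
Product: 23 (1S,4S,5S,6R)-epoxy alcohol
Conditions: VO(acac)2 (5 mol%), t-BuOOH (1.3 equiv, decane), CH2Cl2, 0 °C
Reagents that add atoms: tert-butyl hydroperoxide, CC(C)(C)OO
Why: Vanadium-catalysed hydroxyl-directed epoxidation should select the trisubstituted C5=C6 over the hindered disubstituted C2=C3 and the olefins lacking a free allylic hydroxyl; with ring carbon C3 held out of the olefin plane and the 4S hydroxyl near it (the small O–C–C=C angle vanadium requires), oxygen should arrive on the peripheral face syn to OH and give the erythro 5S,6R oxirane.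

Step 15
Reactants: 23 (1S,4S,5S,6R)-epoxy alcohol
Product: 24 silyl-protected senecioate
Conditions: 3-methylbut-2-enoyl chloride, pyridine, DMAP (cat.), CH2Cl2, 0 °C
Reagents that add atoms: 3-methylbut-2-enoyl chloride, CC(C)=CC(=O)Cl
Why: DMAP-catalysed O-acylation with retention at C4; pyridine as the only base should avoid deconjugation of the acyl group through a vinylketene.

Step 16
Reactants: 24 silyl-protected senecioate
Product: 25 target CNP0318149.1
Conditions: TBAF, AcOH, THF, 0 °C → rt
Reagents that add atoms: none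
Why: Buffered fluoride desilylation should free the primary allylic alcohol without opening the oxirane or cleaving or migrating the allylic ester.

Compound list
1 | geraniol, (2E)-3,7-dimethylocta-2,6-dien-1-ol | CC(C)=CCC/C(C)=C/CO | starting material
2 | geranyl diethyl phosphate | CC(C)=CCC/C(C)=C/COP(=O)(OCC)OCC | intermediate
3 | (S)-[3-ethenyl-3,7-dimethyloct-6-en-1-yn-1-yl]trimethylsilane | CC(C)=CCC[C@](C=C)(C)C#C[Si](C)(C)C | intermediate
4 | B-alkyl-9-BBN adduct of 3, boron on the terminal carbon of the former vinyl group (same spatial arrangement at the quaternary carbon; formally R because boron lowers the CIP rank of that arm) | CC(C)=CCC[C@](CCB1C2CCCC1CCC2)(C)C#C[Si](C)(C)C | intermediate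
5 | (S)-3,7-dimethyl-3-[(trimethylsilyl)ethynyl]oct-6-en-1-ol | CC(C)=CCC[C@](CCO)(C)C#C[Si](C)(C)C | intermediate
6 | (S)-3,7-dimethyl-3-[(trimethylsilyl)ethynyl]oct-6-enal | CC(C)=CCC[C@](CC=O)(C)C#C[Si](C)(C)C | intermediate
7 | (S)-1,1-dibromo-4,8-dimethyl-4-[(trimethylsilyl)ethynyl]nona-1,7-diene | CC(C)=CCC[C@](CC=C(Br)Br)(C)C#C[Si](C)(C)C | intermediate
8 | lithium acetylide of (S)-4,8-dimethyl-4-[(trimethylsilyl)ethynyl]non-7-en-1-yne | CC(C)=CCC[C@](CC#C[Li])(C)C#C[Si](C)(C)C | intermediate
9 | (S)-5,9-dimethyl-5-[(trimethylsilyl)ethynyl]dec-8-en-2-yn-1-ol | CC(C)=CCC[C@](CC#CCO)(C)C#C[Si](C)(C)C | intermediate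
10 | chloromagnesium alkoxide of 11 carrying MgCl on C10 (O–Mg chelate, drawn open; vinyl on C9 cis to C11, magnesium cis to CH2O) | CC(C)=CCC[C@](C/C([Mg]Cl)=C(\C=C)CO[Mg]Cl)(C)C#C[Si](C)(C)C | intermediate
11 | (2E,5S)-2-ethenyl-5,9-dimethyl-5-[(trimethylsilyl)ethynyl]deca-2,8-dien-1-ol | CC(C)=CCC[C@](C/C=C(\C=C)CO)(C)C#C[Si](C)(C)C | intermediate
12 | tert-butyldimethylsilyl ether of 11 | CC(C)=CCC[C@](C/C=C(\C=C)CO[Si](C)(C)C(C)(C)C)(C)C#C[Si](C)(C)C | intermediate
13 | tert-butyl{[(2E,5S)-2-ethenyl-5-ethynyl-5,9-dimethyldeca-2,8-dien-1-yl]oxy}dimethylsilane | CC(C)=CCC[C@](C/C=C(\C=C)CO[Si](C)(C)C(C)(C)C)(C)C#C | intermediate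
14 | prop-2-yn-1-ol (propargyl alcohol) | C#CCO | starting material
15 | bromomagnesium (Z)-3-(bromomagnesio)-2-methylprop-2-en-1-olate (O–Mg chelate, drawn open) | Br[Mg]/C=C(C)\CO[Mg]Br | intermediate
16 | (Z)-3-iodo-2-methylprop-2-en-1-ol | OC/C(C)=C\I | intermediate
17 | (Z)-3-iodo-2-methylprop-2-enal | O=C/C(C)=C\I | intermediate
18 | (E)-alkenyl(dicyclohexyl)borane: 13 with the ethynyl group converted into (E)-CH=CH–B(c-C6H11)2, quaternary centre S | CC(C)=CCC[C@](C/C=C(\C=C)CO[Si](C)(C)C(C)(C)C)(C)/C=C/B(C1CCCCC1)C1CCCCC1 | intermediate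
19 | (E)-alkenyl(methyl)zinc: as 18 with ZnCH3 in place of boron | CC(C)=CCC[C@](C/C=C(\C=C)CO[Si](C)(C)C(C)(C)C)(C)/C=C/[Zn]C | intermediate
20 | acyclic (1S,4S)-iodo-pentaenol: I–C6H=C5(CH3)–C4H(OH)–C3H=C2H–C1(CH3)(homoprenyl)–C11H2–C10H=C9(CH2OTBS)–C8H=C7H2; C5=C6 Z, C2=C3 E, C9=C10 E (vinyl cis to C11) | CC(C)=CCC[C@](C/C=C(\C=C)CO[Si](C)(C)C(C)(C)C)(C)/C=C/[C@H](O)/C(C)=C\I | intermediate
21 | 20 with the C4 oxygen as its 9-BBN borinate and the vinyl arm hydroborated (9-BBN on C7) | CC(C)=CCC[C@](C/C=C(\CCB1C2CCCC1CCC2)CO[Si](C)(C)C(C)(C)C)(C)/C=C/[C@H](OB1C2CCCC1CCC2)/C(C)=C\I | intermediate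
22 | (1S,4S)-macrocyclic allylic alcohol: eleven-membered carbocycle, C2=C3 E, C5=C6 Z (5-methyl), C9=C10 ring-cis (E by CIP) bearing CH2OTBS, C4–OH, C1 bearing methyl and homoprenyl | CC(C)=CCC[C@]1(C)/C=C/[C@H](O)/C(C)=C\CC/C(CO[Si](C)(C)C(C)(C)C)=C\C1 | intermediate
23 | (1S,4S,5S,6R)-epoxy alcohol: 22 with a cis-fused C5–C6 oxirane erythro to the C4 hydroxyl | CC(C)=CCC[C@]1(C)/C=C/[C@H](O)[C@]2(C)O[C@@H]2CC/C(CO[Si](C)(C)C(C)(C)C)=C\C1 | intermediate
24 | silyl-protected senecioate: 3-methylbut-2-enoate ester of 23 at C4 | CC(C)=CCC[C@]1(C)/C=C/[C@H](OC(=O)C=C(C)C)[C@]2(C)O[C@@H]2CC/C(CO[Si](C)(C)C(C)(C)C)=C\C1 | intermediate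
25 | CNP0318149.1: quaternary carbon S, ester carbinol S, oxirane carbons R,R; C2=C3 E; C9=C10 ring-cis with free CH2OH | CC(C)=CCC[C@]1(C)/C=C/[C@H](OC(=O)C=C(C)C)[C@]2(C)O[C@@H]2CC/C(CO)=C\C1 | target

Total step count: 16. Longest linear sequence: 14 steps (steps 1–9 and 12–16, from geraniol); steps 10–11 form the side branch.

Steps most likely to fail

Step 13. Oligomerisation, protodeboronation or β-hydride elimination may outrun closure of the strained eleven-membered ring, or hydroboration may not stay confined to the vinyl arm. The fallback forms the same bond from a preformed organozinc under anhydrous conditions. It sets out from 20: hydroboration with 9-BBN and oxidative work-up would give the C4,C7-diol F1; an Appel reaction (PPh3, I2, imidazole, 0 °C), selective for the primary hydroxyl, the homoallylic iodide F2; TESCl/imidazole the C4 triethylsilyl ether F3. Zinc insertion into the C(sp3)–I bond (Zn dust, LiCl, THF, 30 °C), which leaves the vinyl iodide untouched, followed by slow addition to Pd(0) (Pd2(dba)3, SPhos, THF, 40 °C, high dilution) in an intramolecular Negishi coupling would give the macrocyclic triethylsilyl ether F4. Selective cleavage of the secondary TES ether (PPTS, MeOH, 0 °C) comes back to the route at 22.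

Step 12. The diene terminus may compete with the alkyne for the borane, facial discrimination in the alkenyl transfer to an α-branched β-iodoenal may be insufficient, or the iodoenal may isomerise from Z to E under Lewis-acidic zinc. The fallback separates C–C bond formation from stereocontrol and sets out from 13 and 17. Deprotonation of 13 (n-BuLi, THF, −78 °C) and addition to 17 would give the propargylic alcohol F5 as both C4 epimers; MnO2 the ynone F6; Noyori asymmetric transfer hydrogenation (Ru–TsDPEN–p-cymene, i-PrOH, catalyst antipode chosen for S) the (4S)-propargylic alcohol F7. Alkoxide-directed trans-hydroalumination (Red-Al, THF, 0 °C, then protonolysis) would reduce only the propargylic triple bond to the E-olefin and come back to the route at 20.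

Step 14. The peroxide may be delivered in the threo sense (wrong olefin face for the 4S alcohol), or site selectivity between C5=C6 and C2=C3 may erode. The fallback uses the threo mode deliberately and corrects C4 afterwards; it sets out from 13 and 17. Step 12 run with (+)-MIB would give the (1S,4R)-iodo-pentaenol F8; the same hydroboration/Suzuki–Miyaura closure the (1S,4R)-macrocyclic alcohol F9; hydroxyl-directed epoxidation (Ti(Oi-Pr)4 or VO(acac)2, t-BuOOH), now threo, the (1S,4R,5S,6R)-epoxy alcohol F10. A Mitsunobu esterification with 3-methylbut-2-enoic acid (PPh3, DIAD, toluene, 0 °C) would install the ester with inversion at C4; SN2′ attack at the neopentyl C2 is disfavoured. This comes back to the route at 24.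

Further compounds
F1 | step 13 | C4,C7-diol: 20 with the vinyl arm converted into CH2CH2OH | CC(C)=CCC[C@](C/C=C(\CCO)CO[Si](C)(C)C(C)(C)C)(C)/C=C/[C@H](O)/C(C)=C\I
F2 | step 13 | homoallylic iodide: F1 with the primary hydroxyl replaced by iodine | CC(C)=CCC[C@](C/C=C(\CCI)CO[Si](C)(C)C(C)(C)C)(C)/C=C/[C@H](O)/C(C)=C\I
F3 | step 13 | C4 triethylsilyl ether of F2 | CC(C)=CCC[C@](C/C=C(\CCI)CO[Si](C)(C)C(C)(C)C)(C)/C=C/[C@H](O[Si](CC)(CC)CC)/C(C)=C\I
F4 | step 13 | macrocyclic C4 triethylsilyl ether (TES ether of 22) | CC(C)=CCC[C@]1(C)/C=C/[C@H](O[Si](CC)(CC)CC)/C(C)=C\CC/C(CO[Si](C)(C)C(C)(C)C)=C\C1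
F5 | step 12 | propargylic alcohol from acetylide addition, both C4 epimers | CC(C)=CCC[C@](C/C=C(\C=C)CO[Si](C)(C)C(C)(C)C)(C)C#CC(O)/C(C)=C\I
F6 | step 12 | ynone (C4 ketone) | CC(C)=CCC[C@](C/C=C(\C=C)CO[Si](C)(C)C(C)(C)C)(C)C#CC(=O)/C(C)=C\I
F7 | step 12 | (4S)-propargylic alcohol | CC(C)=CCC[C@](C/C=C(\C=C)CO[Si](C)(C)C(C)(C)C)(C)C#C[C@H](O)/C(C)=C\I
F8 | step 14 | (1S,4R)-iodo-pentaenol, C4 epimer of 20 | CC(C)=CCC[C@](C/C=C(\C=C)CO[Si](C)(C)C(C)(C)C)(C)/C=C/[C@@H](O)/C(C)=C\I
F9 | step 14 | (1S,4R)-macrocyclic allylic alcohol, C4 epimer of 22 | CC(C)=CCC[C@]1(C)/C=C/[C@@H](O)/C(C)=C\CC/C(CO[Si](C)(C)C(C)(C)C)=C\C1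
F10 | step 14 | (1S,4R,5S,6R)-epoxy alcohol, C4 epimer of 23 | CC(C)=CCC[C@]1(C)/C=C/[C@@H](O)[C@]2(C)O[C@@H]2CC/C(CO[Si](C)(C)C(C)(C)C)=C\C1
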